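The ten-membered carbocycle is traced back to a trans-decalin by a fragmentation transform: the C6 oxygen, the C1=C10 olefin and the C14 hydroxyl are read as the three termini of a Grob fragmentation. In the precursor, ring A (C1–C6) and ring B (C6–C10 plus C1) share the C1–C6 bond; C6 carries an axial tertiary hydroxyl and C10 a spiro-epoxide whose equatorial C10–O bond is antiperiplanar to C1–C6. Forming the C6 alkoxide cleaves C1–C6 and opens the epoxide in one operation, giving the C6 ketone, the ring-trans C1=C10 olefin, the C14 oxygen and the cyclodecadiene with C3 and C8 already set; lactone, ester and 1,10-epoxide follow.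

Key step: step 13

Numbering: germacrane numbering of the target is used for all intermediates (ring C1–C10, lactone C11–C13, C14 on C10, C15 on C4); α/β refer to the usual germacranolide drawing (H7 α).
Remark on descriptors: with oxygen on C14 the ring-trans C1=C10 bond (C2 and C9 trans) is (Z) in CIP terms, and it is named so below; the ring-cis C4=C5 bond is (Z) as well.
Assumption: the sense of induction in step 3 is taken from cyclohex-2-enone, where (R)-BINAP gives 3-alkenyl ketones of the same spatial sense as 6; if the monoketal responds in the opposite sense, (S)-BINAP is used.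

Step 1
Reactants: 1 4-methoxy-2-methylphenol
Product: 2 4,4-dimethoxy-2-methylcyclohexa-2,5-dien-1-one
Conditions: PhI(OAc)2, MeOH, 0 °C
Reagents that add atoms: methanol (CO)
Why: Oxidative dearomatisation of a para-methoxyphenol in methanol traps the phenoxenium ion at the methoxy-bearing carbon and gives the quinone monoketal, with no stereocentre formed.

Step 2
Reactants: 3 (2-bromoallyl)trimethylsilane
Product: 5 trimethyl[2-(4,4,5,5-tetramethyl-1,3,2-dioxaborolan-2-yl)prop-2-en-1-yl]silane, via vinyllithium 4 (not isolated)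
Conditions: t-BuLi (2 equiv), Et2O, −78 °C; then 2-isopropoxy-4,4,5,5-tetramethyl-1,3,2-dioxaborolane, −78 → 23 °C
Reagents that add atoms: 2-isopropoxy-4,4,5,5-tetramethyl-1,3,2-dioxaborolane (CC(C)OB1OC(C)(C)C(C)(C)O1)
Why: Bromine–lithium exchange gives the vinyllithium, which is trapped by the isopropoxy boronate (electrophilic borylation), the allylsilane being inert to both reagents.

Step 3
Reactants: 2 4,4-dimethoxy-2-methylcyclohexa-2,5-dien-1-one; 5 trimethyl[2-(4,4,5,5-tetramethyl-1,3,2-dioxaborolan-2-yl)prop-2-en-1-yl]silane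
Product: 6 (5R)-4,4-dimethoxy-2-methyl-5-[3-(trimethylsilyl)prop-1-en-2-yl]cyclohex-2-en-1-one
Conditions: [Rh(cod)Cl]2 (2.5 mol%), (R)-BINAP (6 mol%), KOH (20 mol%), 1,4-dioxane/H2O 10:1, 40 °C
Reagents that add atoms: none
Why: Rhodium-catalysed asymmetric conjugate addition (Hayashi–Miyaura reaction) of the alkenylboronate takes place at C1, the β-carbon of the enone half that lacks the α-methyl group, and the BINAP-bound alkenylrhodium species selects the enone face that sets C1 as drawn.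

Step 4
Reactants: 6 (5R)-4,4-dimethoxy-2-methyl-5-[3-(trimethylsilyl)prop-1-en-2-yl]cyclohex-2-en-1-one
Product: 7 (1R,5R)-4,4-dimethoxy-2-methyl-5-[3-(trimethylsilyl)prop-1-en-2-yl]cyclohex-2-en-1-ol
Conditions: NaBH4, CeCl3·7H2O, MeOH, −78 °C
Reagents that add atoms: none
Why: Luche reduction gives 1,2-reduction only, and hydride should add anti to the side chain on the flap carbon as with 5-substituted cyclohex-2-enones, so the C3 hydroxyl comes out cis to the C1 side chain.

Step 5
Reactants: 7 (1R,5R)-4,4-dimethoxy-2-methyl-5-[3-(trimethylsilyl)prop-1-en-2-yl]cyclohex-2-en-1-ol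
Product: 9 (1S,5R)-4,4-dimethoxy-2-methyl-5-[3-(trimethylsilyl)prop-1-en-2-yl]cyclohex-2-en-1-ol, via 4-nitrobenzoate 8 (not isolated)
Conditions: 4-nitrobenzoic acid, PPh3, DIAD, THF, 0 → 23 °C; then K2CO3 (cat.), MeOH, 23 °C
Reagents that add atoms: 4-nitrobenzoic acid (O=C(O)c1ccc(cc1)[N+](=O)[O-])
Why: Mitsunobu esterification inverts the allylic C3 centre by SN2 displacement of the oxyphosphonium group (SN2' is blocked by the adjacent quaternary ketal carbon) and base-catalysed methanolysis then frees the (3S)-alcohol, trans to the C1 side chain.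

Step 6
Reactants: 9 (1S,5R)-4,4-dimethoxy-2-methyl-5-[3-(trimethylsilyl)prop-1-en-2-yl]cyclohex-2-en-1-ol
Product: 11 (4S,6R)-4-(tert-butyldimethylsilyloxy)-3-methyl-6-[3-(trimethylsilyl)prop-1-en-2-yl]cyclohex-2-en-1-one, via TBS ether ketal 10 (not isolated)
Conditions: TBSCl, imidazole, DMF, 23 °C; then 5% aq. oxalic acid, THF, 0 °C
Reagents that add atoms: tert-butyldimethylsilyl chloride (CC(C)(C)[Si](C)(C)Cl); water (O)
Why: Standard silylation followed by mild acid hydrolysis of the allylic dimethyl ketal unveils the C6 enone without touching the TBS ether or the allylsilane, and no stereocentre is affected.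

Step 7
Reactants: 11 (4S,6R)-4-(tert-butyldimethylsilyloxy)-3-methyl-6-[3-(trimethylsilyl)prop-1-en-2-yl]cyclohex-2-en-1-one
Product: 12 ethyl 2-[(1R,4S,6R)-4-(tert-butyldimethylsilyloxy)-1-hydroxy-3-methyl-6-[3-(trimethylsilyl)prop-1-en-2-yl]cyclohex-2-en-1-yl]acetate
Conditions: LiN(iPr)2, EtOAc, THF, −78 °C; then 11, −78 °C
Reagents that add atoms: ethyl acetate (CCOC(C)=O)
Why: Aldol-type 1,2-addition of the lithium ester enolate to the enone carbonyl should occur from the face opposite the adjacent C1 side chain (equatorial attack of a bulky nucleophile), which sets C6 with C7 trans to C10 and the hydroxyl axial.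

Step 8
Reactants: 12 ethyl 2-[(1R,4S,6R)-4-(tert-butyldimethylsilyloxy)-1-hydroxy-3-methyl-6-[3-(trimethylsilyl)prop-1-en-2-yl]cyclohex-2-en-1-yl]acetate
Product: 13 ethyl 2-[(1R,4S,6R)-4-(tert-butyldimethylsilyloxy)-3-methyl-1-(trimethylsilyloxy)-6-[3-(trimethylsilyl)prop-1-en-2-yl]cyclohex-2-en-1-yl]acetate
Conditions: N-(trimethylsilyl)imidazole, CH2Cl2, 23 °C
Reagents that add atoms: N-(trimethylsilyl)imidazole (C[Si](C)(C)n1ccnc1)
Why: Neutral silylation of the hindered tertiary alcohol avoids Lewis acids that could ionise the tertiary allylic C6–O bond, and the silyl ether later prevents chelation and shields the axial face of ring B.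

Step 9
Reactants: 13 ethyl 2-[(1R,4S,6R)-4-(tert-butyldimethylsilyloxy)-3-methyl-1-(trimethylsilyloxy)-6-[3-(trimethylsilyl)prop-1-en-2-yl]cyclohex-2-en-1-yl]acetate
Product: 14 2-[(1R,4S,6R)-4-(tert-butyldimethylsilyloxy)-3-methyl-1-(trimethylsilyloxy)-6-[3-(trimethylsilyl)prop-1-en-2-yl]cyclohex-2-en-1-yl]acetaldehyde
Conditions: iBu2AlH (1.1 equiv), CH2Cl2, −78 °C
Reagents that add atoms: none
Why: Partial ester reduction stops at the tetrahedral aluminium hemiacetal at −78 °C and gives the C8 aldehyde on work-up.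

Step 10
Reactants: 14 2-[(1R,4S,6R)-4-(tert-butyldimethylsilyloxy)-3-methyl-1-(trimethylsilyloxy)-6-[3-(trimethylsilyl)prop-1-en-2-yl]cyclohex-2-en-1-yl]acetaldehyde
Product: 15 (1R,3S,6R,8R)-3-(tert-butyldimethylsilyloxy)-4-methyl-10-methylidene-6-(trimethylsilyloxy)bicyclo[4.4.0]dec-4-en-8-ol (target numbering; trans-fused)
Conditions: BF3·OEt2 (1.1 equiv), CH2Cl2, −78 °C
Reagents that add atoms: none
Why: Intramolecular Hosomi–Sakurai allylation (6-exo-trig closure through a chair transition state) forms C8–C9 and the exocyclic C10=C14 bond by loss of silicon, and the non-chelating Lewis acid together with the axial C6 silyloxy group keeps the aldehyde oxygen equatorial, so the C8 hydroxyl is equatorial in the trans-decalin.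

Step 11
Reactants: 15 (1R,3S,6R,8R)-3-(tert-butyldimethylsilyloxy)-4-methyl-10-methylidene-6-(trimethylsilyloxy)bicyclo[4.4.0]dec-4-en-8-ol
Product: 16 (1R,3S,6R,8R)-3-(tert-butyldimethylsilyloxy)-8-(4-methoxybenzyloxy)-4-methyl-10-methylidene-6-(trimethylsilyloxy)bicyclo[4.4.0]dec-4-ene
Conditions: NaH, 4-methoxybenzyl chloride, Bu4NI (cat.), THF/DMF, 0 → 23 °C
Reagents that add atoms: 4-methoxybenzyl chloride (COc1ccc(CCl)cc1)
Why: Williamson etherification of the equatorial secondary alkoxide is straightforward, and the tertiary silyl ether cannot migrate because the C6 and C8 oxygens are trans (axial/equatorial) and out of reach of each other.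

Step 12
Reactants: 16 (1R,3S,6R,8R)-3-(tert-butyldimethylsilyloxy)-8-(4-methoxybenzyloxy)-4-methyl-10-methylidene-6-(trimethylsilyloxy)bicyclo[4.4.0]dec-4-ene
Product: 18 (1S,3S,6R,8S,10S)-3-(tert-butyldimethylsilyloxy)-8-(4-methoxybenzyloxy)-4-methylspiro[bicyclo[4.4.0]dec-4-ene-10,2'-oxiran]-6-ol, via epoxide TMS ether 17 (not isolated)
Conditions: mCPBA (1.05 equiv), solid NaHCO3 buffer, CH2Cl2, 0 °C; then K2CO3 (cat.), MeOH, 23 °C
Reagents that add atoms: 3-chloroperoxybenzoic acid (O=C(OO)c1cccc(Cl)c1)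
Why: Peracid (Prilezhaev) epoxidation should reach the exocyclic C10=C14 bond from the equatorial face, because the axial face is closed by the syn-axial C6 silyloxy group, giving the spiro-epoxide with equatorial oxygen, while C4=C5 is deactivated and shielded on both faces by its two allylic silyloxy groups; carbonate-catalysed methanolysis then frees the C6 alcohol.

Step 13
Reactants: 18 (1S,3S,6R,8S,10S)-3-(tert-butyldimethylsilyloxy)-8-(4-methoxybenzyloxy)-4-methylspiro[bicyclo[4.4.0]dec-4-ene-10,2'-oxiran]-6-ol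
Product: 20 (3S,8R,1(10)Z,4Z)-3-(tert-butyldimethylsilyloxy)-8-(4-methoxybenzyloxy)-14-(triethylsilyloxy)-11,12,13-trinorgermacra-1(10),4-dien-6-one, via hydroxy dienone 19 (not isolated)
Conditions: KN(SiMe3)2 (1.05 equiv), THF, −78 → 23 °C; then Et3SiCl, 0 °C
Reagents that add atoms: chlorotriethylsilane (CC[Si](Cl)(CC)CC)
Why: The potassium alkoxide at C6 pushes into the C6–C1 σ bond, which is antiperiplanar to the equatorial C10–O bond of the spiro-epoxide, so that C6=O, C1=C10 and the C14 alkoxide form in one concerted, strain-releasing event. The closest known reaction type is the Grob (Wharton-type) fragmentation of a cyclic 1,3-diol derivative, here in its epoxy-alcohol form with the epoxide as nucleofuge. No ring is closed by bond formation: the ten-membered ring is unveiled by scission of the C1–C6 bond shared by rings A and B, and the primary alkoxide is silylated in the same flask. No stereocentre is created; C3 and C8 pass through unchanged and the centres at C1, C6 and C10 are consumed. The step needs the ring-trans C1=C10 geometry and fragmentation in preference to substitution: the first follows from C2 being equatorial on ring B and hence antiperiplanar to C9, the second from the rigid trans-decalin chair, in which the alkoxide oxygen meets C14 at roughly 120° to the C14–O bond, far from the collinear approach an intramolecular epoxide opening would need. The C4=C5 bond, already cis within ring A, is not touched.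

Step 14
Reactants: 20 (3S,8R,1(10)Z,4Z)-3-(tert-butyldimethylsilyloxy)-8-(4-methoxybenzyloxy)-14-(triethylsilyloxy)-11,12,13-trinorgermacra-1(10),4-dien-6-one
Product: 21 methyl (3S,7R,8R,1(10)Z,4Z)-3-(tert-butyldimethylsilyloxy)-8-(4-methoxybenzyloxy)-6-oxo-14-(triethylsilyloxy)-13-norgermacra-1(10),4-dien-12-oate (C7 side chain β)
Conditions: LiN(iPr)2 (1.1 equiv), THF, −78 °C; methyl bromoacetate, DMPU, −78 → −40 °C
Reagents that add atoms: methyl bromoacetate (COC(=O)CBr)
Why: Kinetic deprotonation can only occur at C7 (C5 is olefinic), and alkylation of the lithium enolate from the outer face of the medium ring (enolate alkylation under macrocyclic, peripheral control) should place the side chain β, cis to the C8 ether, while the cold lithium enolate is expected to resist E1cB loss of the C8 alkoxy group and C7 stays epimerisable should correction be needed.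

Step 15
Reactants: 21 methyl (3S,7R,8R,1(10)Z,4Z)-3-(tert-butyldimethylsilyloxy)-8-(4-methoxybenzyloxy)-6-oxo-14-(triethylsilyloxy)-13-norgermacra-1(10),4-dien-12-oate
Product: 23 (3S,6R,7R,8R,1(10)Z,4Z)-3-(tert-butyldimethylsilyloxy)-8-(4-methoxybenzyloxy)-14-(triethylsilyloxy)-13-norgermacra-1(10),4-dien-12,6-olide (trans-fused lactone), via hydroxy ester 22 (not isolated)
Conditions: NaBH4, CeCl3·7H2O, MeOH, −40 °C; then PPTS (cat.), toluene, 40 °C
Reagents that add atoms: none
Why: Luche reduction attacks only the enone carbonyl, hydride adding antiperiplanar to the pseudoaxial C7–H (the torsionally favoured path for a small hydride, as in axial attack on 2-substituted cyclohexanones) to give the 6α-alcohol trans to the C7 side chain, which closes to the trans-fused γ-lactone by 5-exo-trig acyl substitution.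

Step 16
Reactants: 23 (3S,6R,7R,8R,1(10)Z,4Z)-3-(tert-butyldimethylsilyloxy)-8-(4-methoxybenzyloxy)-14-(triethylsilyloxy)-13-norgermacra-1(10),4-dien-12,6-olide
Product: 26 (3S,6R,7R,8R,1(10)Z,4Z)-3-(tert-butyldimethylsilyloxy)-8-(4-methoxybenzyloxy)-14-(triethylsilyloxy)germacra-1(10),4,11(13)-trien-12,6-olide, via Mannich base 24 (not isolated), via methiodide 25 (not isolated)
Conditions: LiN(iPr)2, THF, −78 °C; CH2=NMe2+ I−, −78 → 0 °C; then MeI, MeOH/CH2Cl2, 23 °C; then aq. NaHCO3, 23 °C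
Reagents that add atoms: dimethylmethylideneammonium iodide (C=[N+](C)C.[I-])
Why: Eschenmoser methylenation: the lactone enolate is aminomethylated at C11 (Mannich reaction) and quaternisation followed by base-induced elimination of trimethylamine gives the exocyclic C11=C13 bond, the transient C11 centre being destroyed again.

Step 17
Reactants: 26 (3S,6R,7R,8R,1(10)Z,4Z)-3-(tert-butyldimethylsilyloxy)-8-(4-methoxybenzyloxy)-14-(triethylsilyloxy)germacra-1(10),4,11(13)-trien-12,6-olide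
Product: 27 (3S,6R,7R,8R,1(10)Z,4Z)-3-(tert-butyldimethylsilyloxy)-8-hydroxy-14-(triethylsilyloxy)germacra-1(10),4,11(13)-trien-12,6-olide
Conditions: DDQ, CH2Cl2/pH 7 buffer 10:1, 0 °C
Reagents that add atoms: none
Why: Oxidative cleavage of the electron-rich p-methoxybenzyl ether (hydride abstraction by DDQ, hydrolysis of the oxocarbenium ion) frees the C8 alcohol and leaves silyl ethers, olefins and the methylene lactone untouched.

Step 18
Reactants: 27 (3S,6R,7R,8R,1(10)Z,4Z)-3-(tert-butyldimethylsilyloxy)-8-hydroxy-14-(triethylsilyloxy)germacra-1(10),4,11(13)-trien-12,6-olide; 28 (R)-2-methylbutanoic acid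
Product: 29 (3S,6R,7R,8R,1(10)Z,4Z)-3-(tert-butyldimethylsilyloxy)-8-[(2R)-2-methylbutanoyloxy]-14-(triethylsilyloxy)germacra-1(10),4,11(13)-trien-12,6-olide
Conditions: DCC, DMAP (cat.), CH2Cl2, 0 → 23 °C
Reagents that add atoms: none
Why: Steglich esterification acylates the only free hydroxyl, and with catalytic DMAP at low temperature the α-stereocentre of the acid is not expected to epimerise.

Step 19
Reactants: 29 (3S,6R,7R,8R,1(10)Z,4Z)-3-(tert-butyldimethylsilyloxy)-8-[(2R)-2-methylbutanoyloxy]-14-(triethylsilyloxy)germacra-1(10),4,11(13)-trien-12,6-olide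
Product: 30 (3S,6R,7R,8R,1(10)Z,4Z)-3-(tert-butyldimethylsilyloxy)-14-hydroxy-8-[(2R)-2-methylbutanoyloxy]germacra-1(10),4,11(13)-trien-12,6-olide
Conditions: PPTS, MeOH/CH2Cl2, 0 °C
Reagents that add atoms: none
Why: Acid-catalysed methanolysis (selective desilylation) removes the primary allylic triethylsilyl ether much faster than the hindered secondary TBS ether at C3.

Step 20
Reactants: 30 (3S,6R,7R,8R,1(10)Z,4Z)-3-(tert-butyldimethylsilyloxy)-14-hydroxy-8-[(2R)-2-methylbutanoyloxy]germacra-1(10),4,11(13)-trien-12,6-olide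
Product: 31 (1R,3S,6R,7R,8R,10S,4Z)-3-(tert-butyldimethylsilyloxy)-1,10-epoxy-14-hydroxy-8-[(2R)-2-methylbutanoyloxy]germacra-4,11(13)-dien-12,6-olide
Conditions: Ti(OiPr)4 (0.5 equiv), L-(+)-diethyl tartrate (0.6 equiv), t-BuOOH, 4 Å MS, CH2Cl2, −20 °C
Reagents that add atoms: tert-butyl hydroperoxide (CC(C)(C)OO)
Why: Sharpless asymmetric epoxidation: titanium binds the C14 allylic alcohol so only C1=C10 is oxidised, and the L-(+)-tartrate complex delivers oxygen to the face that gives the (1R,10S)-epoxide (the same local sense as in the (2S)-epoxy alcohols from simple allylic alcohols), while the silylated C3 allylic system and the electron-poor methylene lactone do not react.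

Step 21
Reactants: 31 (1R,3S,6R,7R,8R,10S,4Z)-3-(tert-butyldimethylsilyloxy)-1,10-epoxy-14-hydroxy-8-[(2R)-2-methylbutanoyloxy]germacra-4,11(13)-dien-12,6-olide
Product: 32 (1R,3S,6R,7R,8R,10S,4Z)-1,10-epoxy-3,14-dihydroxy-8-[(2R)-2-methylbutanoyloxy]germacra-4,11(13)-dien-12,6-olide (CNP0356520.1)
Conditions: HF·pyridine, pyridine, THF, 0 → 23 °C
Reagents that add atoms: none
Why: Buffered fluoride desilylation cleaves the last silyl ether under weakly acidic conditions that should neither open the epoxide, nor trigger Payne rearrangement, nor add to the methylene lactone.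

Compound list
1 | 4-methoxy-2-methylphenol | COc1ccc(O)c(C)c1 | starting material
2 | 4,4-dimethoxy-2-methylcyclohexa-2,5-dien-1-one | O=C1C(C)=CC(OC)(OC)C=C1 | intermediate
3 | (2-bromoallyl)trimethylsilane | C=C(Br)C[Si](C)(C)C | starting material
4 | [3-(trimethylsilyl)prop-1-en-2-yl]lithium | [Li]C(=C)C[Si](C)(C)C | intermediate
5 | trimethyl[2-(4,4,5,5-tetramethyl-1,3,2-dioxaborolan-2-yl)prop-2-en-1-yl]silane | C=C(C[Si](C)(C)C)B1OC(C)(C)C(C)(C)O1 | intermediate
6 | (5R)-4,4-dimethoxy-2-methyl-5-[3-(trimethylsilyl)prop-1-en-2-yl]cyclohex-2-en-1-one | O=C1C(C)=CC(OC)(OC)[C@@H](C(=C)C[Si](C)(C)C)C1 | intermediate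
7 | (1R,5R)-4,4-dimethoxy-2-methyl-5-[3-(trimethylsilyl)prop-1-en-2-yl]cyclohex-2-en-1-ol (OH cis to side chain) | O[C@H]1C(C)=CC(OC)(OC)[C@@H](C(=C)C[Si](C)(C)C)C1 | intermediate
8 | (1S,5R)-4,4-dimethoxy-2-methyl-5-[3-(trimethylsilyl)prop-1-en-2-yl]cyclohex-2-en-1-yl 4-nitrobenzoate | O=C(O[C@@H]1C(C)=CC(OC)(OC)[C@@H](C(=C)C[Si](C)(C)C)C1)c1ccc(cc1)[N+](=O)[O-] | intermediate
9 | (1S,5R)-4,4-dimethoxy-2-methyl-5-[3-(trimethylsilyl)prop-1-en-2-yl]cyclohex-2-en-1-ol (OH trans to side chain) | O[C@@H]1C(C)=CC(OC)(OC)[C@@H](C(=C)C[Si](C)(C)C)C1 | intermediate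
10 | tert-butyl{[(1S,5R)-4,4-dimethoxy-2-methyl-5-[3-(trimethylsilyl)prop-1-en-2-yl]cyclohex-2-en-1-yl]oxy}dimethylsilane | CC(C)(C)[Si](C)(C)O[C@@H]1C(C)=CC(OC)(OC)[C@@H](C(=C)C[Si](C)(C)C)C1 | intermediate
11 | (4S,6R)-4-(tert-butyldimethylsilyloxy)-3-methyl-6-[3-(trimethylsilyl)prop-1-en-2-yl]cyclohex-2-en-1-one | O=C1C=C(C)[C@@H](O[Si](C)(C)C(C)(C)C)C[C@@H]1C(=C)C[Si](C)(C)C | intermediate
12 | ethyl 2-[(1R,4S,6R)-4-(tert-butyldimethylsilyloxy)-1-hydroxy-3-methyl-6-[3-(trimethylsilyl)prop-1-en-2-yl]cyclohex-2-en-1-yl]acetate | CCOC(=O)C[C@@]1(O)C=C(C)[C@@H](O[Si](C)(C)C(C)(C)C)C[C@@H]1C(=C)C[Si](C)(C)C | intermediate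
13 | ethyl 2-[(1R,4S,6R)-4-(tert-butyldimethylsilyloxy)-3-methyl-1-(trimethylsilyloxy)-6-[3-(trimethylsilyl)prop-1-en-2-yl]cyclohex-2-en-1-yl]acetate | CCOC(=O)C[C@@]1(O[Si](C)(C)C)C=C(C)[C@@H](O[Si](C)(C)C(C)(C)C)C[C@@H]1C(=C)C[Si](C)(C)C | intermediate
14 | 2-[(1R,4S,6R)-4-(tert-butyldimethylsilyloxy)-3-methyl-1-(trimethylsilyloxy)-6-[3-(trimethylsilyl)prop-1-en-2-yl]cyclohex-2-en-1-yl]acetaldehyde | O=CC[C@@]1(O[Si](C)(C)C)C=C(C)[C@@H](O[Si](C)(C)C(C)(C)C)C[C@@H]1C(=C)C[Si](C)(C)C | intermediate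
15 | (1R,3S,6R,8R)-3-(tert-butyldimethylsilyloxy)-4-methyl-10-methylidene-6-(trimethylsilyloxy)bicyclo[4.4.0]dec-4-en-8-ol (target numbering; trans-decalin, C6–O axial, C8–OH equatorial) | C[Si](C)(C)O[C@]12C=C(C)[C@@H](O[Si](C)(C)C(C)(C)C)C[C@@H]1C(=C)C[C@@H](O)C2 | intermediate
16 | (1R,3S,6R,8R)-3-(tert-butyldimethylsilyloxy)-8-(4-methoxybenzyloxy)-4-methyl-10-methylidene-6-(trimethylsilyloxy)bicyclo[4.4.0]dec-4-ene | C[Si](C)(C)O[C@]12C=C(C)[C@@H](O[Si](C)(C)C(C)(C)C)C[C@@H]1C(=C)C[C@@H](OCc3ccc(OC)cc3)C2 | intermediate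
17 | (1R,3S,6R,8R,10S)-3-(tert-butyldimethylsilyloxy)-8-(4-methoxybenzyloxy)-4-methyl-6-(trimethylsilyloxy)spiro[bicyclo[4.4.0]dec-4-ene-10,2'-oxirane] (epoxide oxygen equatorial) | C[Si](C)(C)O[C@]12C=C(C)[C@@H](O[Si](C)(C)C(C)(C)C)C[C@@H]1[C@]3(CO3)C[C@@H](OCc4ccc(OC)cc4)C2 | intermediate
18 | (1S,3S,6R,8S,10S)-3-(tert-butyldimethylsilyloxy)-8-(4-methoxybenzyloxy)-4-methylspiro[bicyclo[4.4.0]dec-4-ene-10,2'-oxiran]-6-ol (same geometry as 17; the C1 and C8 descriptors change only through CIP priorities) | O[C@]12C=C(C)[C@@H](O[Si](C)(C)C(C)(C)C)C[C@@H]1[C@]3(CO3)C[C@@H](OCc4ccc(OC)cc4)C2 | intermediate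
19 | (3S,8R,1(10)Z,4Z)-3-(tert-butyldimethylsilyloxy)-14-hydroxy-8-(4-methoxybenzyloxy)-11,12,13-trinorgermacra-1(10),4-dien-6-one, formed as its potassium alkoxide | O=C1/C=C(/C)[C@@H](O[Si](C)(C)C(C)(C)C)C/C=C(CO)/C[C@@H](OCc2ccc(OC)cc2)C1 | intermediate
20 | (3S,8R,1(10)Z,4Z)-3-(tert-butyldimethylsilyloxy)-8-(4-methoxybenzyloxy)-14-(triethylsilyloxy)-11,12,13-trinorgermacra-1(10),4-dien-6-one | O=C1/C=C(/C)[C@@H](O[Si](C)(C)C(C)(C)C)C/C=C(CO[Si](CC)(CC)CC)/C[C@@H](OCc2ccc(OC)cc2)C1 | intermediate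
21 | methyl (3S,7R,8R,1(10)Z,4Z)-3-(tert-butyldimethylsilyloxy)-8-(4-methoxybenzyloxy)-6-oxo-14-(triethylsilyloxy)-13-norgermacra-1(10),4-dien-12-oate | O=C1/C=C(/C)[C@@H](O[Si](C)(C)C(C)(C)C)C/C=C(CO[Si](CC)(CC)CC)/C[C@@H](OCc2ccc(OC)cc2)[C@H]1CC(=O)OC | intermediate
22 | methyl (3S,6R,7S,8R,1(10)Z,4Z)-3-(tert-butyldimethylsilyloxy)-6-hydroxy-8-(4-methoxybenzyloxy)-14-(triethylsilyloxy)-13-norgermacra-1(10),4-dien-12-oate (6α-OH) | O[C@@H]1/C=C(/C)[C@@H](O[Si](C)(C)C(C)(C)C)C/C=C(CO[Si](CC)(CC)CC)/C[C@@H](OCc2ccc(OC)cc2)[C@H]1CC(=O)OC | intermediate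
23 | (3S,6R,7R,8R,1(10)Z,4Z)-3-(tert-butyldimethylsilyloxy)-8-(4-methoxybenzyloxy)-14-(triethylsilyloxy)-13-norgermacra-1(10),4-dien-12,6-olide | C1C(=O)O[C@@H]2/C=C(/C)[C@@H](O[Si](C)(C)C(C)(C)C)C/C=C(CO[Si](CC)(CC)CC)/C[C@@H](OCc3ccc(OC)cc3)[C@@H]12 | intermediate
24 | 13-(dimethylamino) derivative of 23 (Mannich base; C11 configuration not defined) | CN(C)CC1C(=O)O[C@@H]2/C=C(/C)[C@@H](O[Si](C)(C)C(C)(C)C)C/C=C(CO[Si](CC)(CC)CC)/C[C@@H](OCc3ccc(OC)cc3)[C@@H]12 | intermediate
25 | 13-(trimethylammonio) derivative of 23, iodide salt | C[N+](C)(C)CC1C(=O)O[C@@H]2/C=C(/C)[C@@H](O[Si](C)(C)C(C)(C)C)C/C=C(CO[Si](CC)(CC)CC)/C[C@@H](OCc3ccc(OC)cc3)[C@@H]12.[I-] | intermediate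
26 | (3S,6R,7R,8R,1(10)Z,4Z)-3-(tert-butyldimethylsilyloxy)-8-(4-methoxybenzyloxy)-14-(triethylsilyloxy)germacra-1(10),4,11(13)-trien-12,6-olide | C=C1C(=O)O[C@@H]2/C=C(/C)[C@@H](O[Si](C)(C)C(C)(C)C)C/C=C(CO[Si](CC)(CC)CC)/C[C@@H](OCc3ccc(OC)cc3)[C@@H]12 | intermediate
27 | (3S,6R,7R,8R,1(10)Z,4Z)-3-(tert-butyldimethylsilyloxy)-8-hydroxy-14-(triethylsilyloxy)germacra-1(10),4,11(13)-trien-12,6-olide | C=C1C(=O)O[C@@H]2/C=C(/C)[C@@H](O[Si](C)(C)C(C)(C)C)C/C=C(CO[Si](CC)(CC)CC)/C[C@@H](O)[C@@H]12 | intermediate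
28 | (R)-2-methylbutanoic acid | CC[C@@H](C)C(=O)O | starting material
29 | (3S,6R,7R,8R,1(10)Z,4Z)-3-(tert-butyldimethylsilyloxy)-8-[(2R)-2-methylbutanoyloxy]-14-(triethylsilyloxy)germacra-1(10),4,11(13)-trien-12,6-olide | C=C1C(=O)O[C@@H]2/C=C(/C)[C@@H](O[Si](C)(C)C(C)(C)C)C/C=C(CO[Si](CC)(CC)CC)/C[C@@H](OC(=O)[C@H](C)CC)[C@@H]12 | intermediate
30 | (3S,6R,7R,8R,1(10)Z,4Z)-3-(tert-butyldimethylsilyloxy)-14-hydroxy-8-[(2R)-2-methylbutanoyloxy]germacra-1(10),4,11(13)-trien-12,6-olide | C=C1C(=O)O[C@@H]2/C=C(/C)[C@@H](O[Si](C)(C)C(C)(C)C)C/C=C(CO)/C[C@@H](OC(=O)[C@H](C)CC)[C@@H]12 | intermediate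
31 | (1R,3S,6R,7R,8R,10S,4Z)-3-(tert-butyldimethylsilyloxy)-1,10-epoxy-14-hydroxy-8-[(2R)-2-methylbutanoyloxy]germacra-4,11(13)-dien-12,6-olide (1β,10α-epoxide) | C=C1C(=O)O[C@@H]2/C=C(/C)[C@@H](O[Si](C)(C)C(C)(C)C)C[C@H]3O[C@]3(CO)C[C@@H](OC(=O)[C@H](C)CC)[C@@H]12 | intermediate
32 | (1R,3S,6R,7R,8R,10S,4Z)-1,10-epoxy-3,14-dihydroxy-8-[(2R)-2-methylbutanoyloxy]germacra-4,11(13)-dien-12,6-olide | C=C1C(=O)O[C@@H]2/C=C(/C)[C@@H](O)C[C@H]3O[C@]3(CO)C[C@@H](OC(=O)[C@H](C)CC)[C@@H]12 | target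

Total step count: 21. Longest linear sequence: 20 steps (from 1 through steps 1 and 3–21); step 2 is a one-step side branch and acid 28 is purchased.

Steps most likely to fail

Step 13. The alkoxide may fragment sluggishly, or the base may expel the C8 alkoxy group (E1cB) from the newly formed ketone before the product is trapped. The fallback changes the activation from alkoxide push to Lewis-acid pull: starting from 18, Ti(OiPr)4 in toluene at 60–80 °C forms the C6 titanium alkoxide and activates the epoxide under non-basic conditions, giving hydroxy dienone 19 as an isolated compound. Separate silylation (Et3SiCl, imidazole, CH2Cl2) then returns to the route at 20.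

Step 14. The enolate may lose the C8 p-methoxybenzyloxy group by β-elimination, or the electrophile may enter from the wrong face of the medium-ring enolate. The fallback avoids a free enolate: starting from 20, soft enolisation (Me3SiOTf, Et3N, CH2Cl2, −78 °C) gives the C6 trimethylsilyl enol ether F1. Lewis-acid alkylation of F1 with methyl 2-chloro-2-(phenylsulfanyl)acetate (ZnBr2, CH2Cl2) gives the α-phenylsulfanyl ester F2. Radical desulfurisation of F2 (Bu3SnH, AIBN, benzene, 80 °C) returns to the route at 21. If the C7 epimer dominates, it can be equilibrated through the ketone with DBU before reduction.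

Step 15. Hydride may be delivered to the other face of the C6 carbonyl, which leads to the 6β-alcohol and, after ring closure, the cis-fused lactone. The fallback corrects C6 at the lactonisation stage: starting from 21, the same reduction and ring closure would then give the 6-epi (cis-fused) lactone F3. Saponification (LiOH, THF/H2O) opens F3 to the 6β-hydroxy acid F4. Mitsunobu lactonisation of F4 (PPh3, DIAD, THF, high dilution) closes the ring with inversion at the allylic C6 and returns to the route at 23.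

Further compounds
F0 | step 13 | none | none
F1 | step 14 | C6 trimethylsilyl enol ether of 20 (C6=C7) | C[Si](C)(C)OC=1/C=C(/C)[C@@H](O[Si](C)(C)C(C)(C)C)C/C=C(CO[Si](CC)(CC)CC)/C[C@@H](OCc2ccc(OC)cc2)C=1
F2 | step 14 | methyl ester 21 bearing a phenylsulfanyl group at C11 (C11 configuration not defined) | O=C1/C=C(/C)[C@@H](O[Si](C)(C)C(C)(C)C)C/C=C(CO[Si](CC)(CC)CC)/C[C@@H](OCc2ccc(OC)cc2)[C@H]1C(Sc3ccccc3)C(=O)OC
F3 | step 15 | 6-epi (cis-fused) lactone of 23 | C1C(=O)O[C@H]2/C=C(/C)[C@@H](O[Si](C)(C)C(C)(C)C)C/C=C(CO[Si](CC)(CC)CC)/C[C@@H](OCc3ccc(OC)cc3)[C@@H]12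
F4 | step 15 | 6β-hydroxy acid from F3 | O[C@H]1/C=C(/C)[C@@H](O[Si](C)(C)C(C)(C)C)C/C=C(CO[Si](CC)(CC)CC)/C[C@@H](OCc2ccc(OC)cc2)[C@H]1CC(=O)O
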